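**Retrosynthetic overview**

1. The target is epigallocatechin-(4β→6)-epigallocatechin gallate: upper unit rings A, C, B (locants marked U), lower unit aromatic ring D, pyran ring F and aryl ring E (locants marked L), galloyl ester on O-3(L). Every hydroxyl, O-3(U) included, is carried as a benzyl ether, so one hydrogenolysis ends the route.
2. Ring F is formed last. The strategy rests on the cis pair aryl at C-2(L) / galloyloxy at C-3(L) of ring F, read as a (Z)-2-arylvinyl gallate laid across the four atoms O–C-8a(L)–C-4a(L)–C-4(L)H2 of an ortho-quinone methide of ring D; the [4+2] union makes C-3(L)–C-4(L) and O-1(L)–C-2(L).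
3. The methide comes from a ring D salicyl alcohol whose only free phenol is para to the interflavan bond C-4(U)–C-6(L), so closure can give only the 4→6 isomer. It is reached from the C-4(U) phloroglucinol adduct of a 4-alkoxy hexa-O-benzyl epigallocatechin (symmetric nucleophile, no regiochemical question) by silylation of the least hindered phenol, benzylation, desilylation, ortho-formylation and reduction.
4. The (Z)-enol gallate comes from 3,4,5-tris(benzyloxy)phenylacetylene and 3,4,5-tris(benzyloxy)benzoic acid by ruthenium-catalysed anti-Markovnikov addition.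
5. Ring order: A/C/B taken intact from (−)-epigallocatechin, then ring D attached at C-4(U), then ring F closed in the key step with ring E and the ester already in place.

Key step: step 12

Assumption: the sense of induction of the binaphthyl phosphoric acid on the enol ester face cannot be predicted for this substrate class; the enantiomer chosen is whichever proves to be the one giving the (2R,3R) lower unit.

In monomer names the primed locants 3′,4′,5′ are the ring B positions as usual; 4β means trans to the 3-oxygen.

Step 1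
Reactants: 1 (−)-epigallocatechin
Product: 2 5,7,3′,4′,5′-penta-O-benzyl-(−)-epigallocatechin (2R,3R; free 3-OH)
Conditions: BnBr (5.5 equiv), K2CO3, DMF, argon, −10 °C → rt
Reagents that add atoms: benzyl bromide, BrCc1ccccc1
Why: Williamson etherification with carbonate alkylates only the five phenols and leaves the secondary 3-OH free, while low temperature and exclusion of air limit C-benzylation and oxidation of the pyrogallol ring; no stereocentre is touched.

Step 2
Reactants: 2 penta-O-benzyl-(−)-epigallocatechin
Product: 3 4β-(2-ethoxyethoxy)-5,7,3′,4′,5′-penta-O-benzylepigallocatechin (2,3-cis, 3,4-trans)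
Conditions: DDQ (2 equiv), 2-ethoxyethanol (5 equiv), CH2Cl2, rt
Reagents that add atoms: 2-ethoxyethanol, CCOCCO
Why: DDQ benzylic oxidation removes hydride from C-4, activated by the 5,7-dialkoxy ring A, and the resulting cation is trapped by the alcohol on the β face, anti to the α-oriented 2-aryl and 3-OH groups, which sets C-4 as 3,4-trans.

Step 3
Reactants: 3 4β-(2-ethoxyethoxy) penta-O-benzyl flavan-3-ol
Product: 4 3-O-benzyl-4β-(2-ethoxyethoxy)-5,7,3′,4′,5′-penta-O-benzylepigallocatechin
Conditions: NaH, BnBr, Bu4NI (cat.), THF/DMF, 0 °C → rt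
Reagents that add atoms: benzyl bromide, BrCc1ccccc1
Why: Williamson etherification of the secondary alkoxide proceeds without touching the base-stable C-4 benzylic ether or any stereocentre, and it removes the last free hydroxyl before the Mitsunobu step.

Step 4
Reactants: 4 hexa-O-benzyl 4β-(2-ethoxyethoxy) electrophile; 5 phloroglucinol (anhydrous, 5 equiv)
Product: 6 hexa-O-benzyl epigallocatechin-(4β→2)-phloroglucinol, the 4β-(2,4,6-trihydroxyphenyl) adduct
Conditions: BF3·OEt2 (0.2 equiv), THF/CH2Cl2, −20 → 0 °C, argon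
Reagents that add atoms: none
Why: Lewis acid ionisation of the 4-alkoxy group gives the flavan-4-yl cation, and Friedel–Crafts C-alkylation of phloroglucinol (three equivalent positions, excess nucleophile against double alkylation) occurs from the β face, anti to the 3-OBn and 2-aryl groups, which sets the 4β (3,4-trans) centre.

Step 5
Reactants: 6 phloroglucinol adduct (ring D triol)
Product: 7 ring D mono-TBDPS ether of 6, silylated on the oxygen para to the interflavan bond
Conditions: TBDPSCl (1.05 equiv), imidazole, DMF, −20 → 0 °C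
Reagents that add atoms: tert-butyl(chloro)diphenylsilane, CC(C)(C)[Si](Cl)(c1ccccc1)c1ccccc1
Why: In this site-selective silylation the bulky chlorosilane should take the only phenol flanked by two ring hydrogens, because the two ortho phenols are shielded by the flavan-4-yl group.

Step 6
Reactants: 7 para-O-TBDPS ring D diol
Product: 8 octa-O-benzyl para-O-TBDPS adduct, 4β-[2,6-bis(benzyloxy)-4-(tert-butyldiphenylsilyloxy)phenyl]
Conditions: BnOH (3 equiv), PPh3 (3 equiv), DIAD (3 equiv), THF, 0 °C → rt
Reagents that add atoms: benzyl alcohol, OCc1ccccc1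
Why: Mitsunobu etherification benzylates the two remaining phenols under neutral conditions, so the aryl silyl ether is not cleaved or transferred by phenoxide as it could be with carbonate and benzyl bromide.

Step 7
Reactants: 8 octa-O-benzyl para-O-TBDPS adduct
Product: 9 octa-O-benzyl para-phenol, 4β-[2,6-bis(benzyloxy)-4-hydroxyphenyl]
Conditions: TBAF (1.1 equiv), AcOH (1.1 equiv), THF, 0 °C
Reagents that add atoms: none
Why: Buffered fluoride desilylation cleaves the aryl silyl ether quickly and leaves all benzyl ethers untouched.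

Step 8
Reactants: 9 octa-O-benzyl para-phenol
Product: 10 salicylaldehyde, 4β-[2,6-bis(benzyloxy)-3-formyl-4-hydroxyphenyl]
Conditions: MgCl2, Et3N, (CH2O)n, THF, reflux; dilute HCl work-up
Reagents that add atoms: paraformaldehyde (as formaldehyde), C=O
Why: In this magnesium phenoxide-directed ortho-formylation (Casnati–Skattebøl) formaldehyde is delivered within the chelate to a position ortho to the only free phenol and the hydroxymethyl stage is oxidised by a second formaldehyde, so the two equivalent ortho positions of ring D react and ring A, which has no free phenol, does not.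

Step 9
Reactants: 10 salicylaldehyde
Product: 11 salicyl alcohol, 4β-[2,6-bis(benzyloxy)-4-hydroxy-3-(hydroxymethyl)phenyl]
Conditions: NaBH4, THF/MeOH, 0 °C; buffered (pH 7) work-up, used at once
Reagents that add atoms: none
Why: Borohydride reduction of the aldehyde is chemoselective here, and the neutral work-up and immediate use avoid early ionisation of the very electron-rich benzylic alcohol.

Step 10
Reactants: 12 3,4,5-tris(benzyloxy)benzaldehyde
Product: 13 1,2,3-tris(benzyloxy)-5-ethynylbenzene
Conditions: dimethyl (1-diazo-2-oxopropyl)phosphonate (1.3 equiv), K2CO3, MeOH/THF, rt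
Reagents that add atoms: dimethyl (1-diazo-2-oxopropyl)phosphonate, COP(=O)(OC)C(=[N+]=[N-])C(C)=O
Why: In the Seyferth–Gilbert homologation (Ohira–Bestmann variant) methanolysis releases the diazomethylphosphonate anion, which olefinates the aldehyde, and loss of N2 with 1,2-hydrogen shift gives the terminal alkyne.

Step 11
Reactants: 13 tris(benzyloxy)phenylacetylene (1.2 equiv); 14 3,4,5-tris(benzyloxy)benzoic acid
Product: 15 (Z)-2-[3,4,5-tris(benzyloxy)phenyl]ethenyl 3,4,5-tris(benzyloxy)benzoate
Conditions: Ru(η3-CH2C(CH3)CH2)2(Ph2P(CH2)4PPh2) (5 mol%), toluene, 65 °C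
Reagents that add atoms: none
Why: In this ruthenium-catalysed anti-Markovnikov addition of a carboxylic acid to a terminal alkyne the carboxylate attacks the α-carbon of a ruthenium vinylidene and protonolysis releases the (Z)-enol ester, as known for arylacetylenes with benzoic acids.

Step 12
Reactants: 11 salicyl alcohol (added slowly); 15 (Z)-enol gallate (3 equiv)
Product: 17 tetradeca-O-benzyl epigallocatechin-(4β→6)-epigallocatechin 3-O-gallate, via ortho-quinone methide 16 (not isolated)
Conditions: 3,3′-bis(2,4,6-triisopropylphenyl)-1,1′-binaphthyl-2,2′-diyl hydrogen phosphate (10 mol%, as the single enantiomer that leads to 17), 5 Å molecular sieves, toluene, 0 °C, 11 added by syringe pump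
Reagents that add atoms: none
Why: Proposed new method: the phosphoric acid should dehydrate 11 (ionisation is eased by the benzyloxy groups ortho and para to the benzylic carbon) to the ortho-quinone methide 16, which stays hydrogen-bonded to the chiral phosphate, and 15 then adds across C-4(L)H2=C-4a(L)–C-8a(L)=O in an inverse-electron-demand hetero-Diels–Alder reaction in which the acyloxy-bearing carbon bonds to the methide carbon (C-3(L)–C-4(L)) and the ring D oxygen to the benzylic carbon (O-1(L)–C-2(L)), because in the asynchronous transition state the positive charge sits best on the carbon carrying the 4-benzyloxyaryl donor whereas the ester oxygen is only a weak donor. The closest known reaction type is the chiral phosphoric acid or N-triflylphosphoramide catalysed [4+2] cycloaddition of ortho-quinone methides made in the flask with styrenes, enol ethers and enecarbamates; an enol ester as the 2π partner and an unsubstituted methide carbon on a flavan-bearing ring have not been shown. Ring F is closed by the cycloaddition itself, and were bond formation stepwise the second bond would arise by collapse of the ring D oxygen onto the benzylic cation in a six-membered closure that keeps both former alkene carbons in the ring. The cis relation of C-2(L) and C-3(L) follows from suprafacial addition to the (Z)-alkene, and their absolute configuration (2R,3R) is set by the face of 15 that the phosphate pocket presents to the methide, since C-4(L) is not a stereocentre and the upper-unit centres are too remote to bias the approach. The step needs regiocontrol (aryl at C-2(L)), retention of the alkene geometry, face selectivity and a single methide site: the first rests on the ring E donor, the second on a short-lived or absent cation, the third on the catalyst, and the last on the only free phenol of 11 being para to the interflavan bond, so that only the 4→6 isomer can form. Slow addition of 11 into excess 15 keeps the methide concentration low and should hold back Friedel–Crafts self-condensation at C-8(L) and at ring A.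

Step 13
Reactants: 17 tetradeca-O-benzyl dimer
Product: 18 epigallocatechin-(4β→6)-epigallocatechin 3-O-gallate, upper unit (2R,3R,4S), lower unit (2R,3R) (target, CNP0204196.2)
Conditions: H2 (1 atm), Pd(OH)2/C, THF/MeOH, rt; filtration under argon
Reagents that add atoms: none
Why: Catalytic hydrogenolysis cleaves the thirteen aryl benzyl ethers and the one alkyl benzyl ether under neutral conditions that leave the gallate ester, the interflavan bond and all five stereocentres untouched.

**Compound list**

1 | (−)-epigallocatechin | O[C@@H]1Cc2c(O)cc(O)cc2O[C@@H]1c1cc(O)c(O)c(O)c1 | starting material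
2 | 5,7,3′,4′,5′-penta-O-benzyl-(−)-epigallocatechin | O[C@@H]1Cc2c(OCc5ccccc5)cc(OCc5ccccc5)cc2O[C@@H]1c1cc(OCc5ccccc5)c(OCc5ccccc5)c(OCc5ccccc5)c1 | intermediate
3 | 4β-(2-ethoxyethoxy)-5,7,3′,4′,5′-penta-O-benzylepigallocatechin | CCOCCO[C@H]3c4c(OCc5ccccc5)cc(OCc5ccccc5)cc4O[C@H](c4cc(OCc5ccccc5)c(OCc5ccccc5)c(OCc5ccccc5)c4)[C@@H]3O | intermediate
4 | 3-O-benzyl-4β-(2-ethoxyethoxy)-5,7,3′,4′,5′-penta-O-benzylepigallocatechin | CCOCCO[C@H]3c4c(OCc5ccccc5)cc(OCc5ccccc5)cc4O[C@H](c4cc(OCc5ccccc5)c(OCc5ccccc5)c(OCc5ccccc5)c4)[C@@H]3OCc5ccccc5 | intermediate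
5 | phloroglucinol | Oc1cc(O)cc(O)c1 | starting material
6 | hexa-O-benzyl epigallocatechin-(4β→2)-phloroglucinol (4β-(2,4,6-trihydroxyphenyl) adduct) | Oc1cc(O)c(c(O)c1)[C@H]3c4c(OCc5ccccc5)cc(OCc5ccccc5)cc4O[C@H](c4cc(OCc5ccccc5)c(OCc5ccccc5)c(OCc5ccccc5)c4)[C@@H]3OCc5ccccc5 | intermediate
7 | para-O-TBDPS ether of 6 (4β-[4-(tert-butyldiphenylsilyloxy)-2,6-dihydroxyphenyl]) | CC(C)(C)[Si](c1ccccc1)(c1ccccc1)Oc1cc(O)c(c(O)c1)[C@H]3c4c(OCc5ccccc5)cc(OCc5ccccc5)cc4O[C@H](c4cc(OCc5ccccc5)c(OCc5ccccc5)c(OCc5ccccc5)c4)[C@@H]3OCc5ccccc5 | intermediate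
8 | octa-O-benzyl para-O-TBDPS adduct (4β-[2,6-bis(benzyloxy)-4-(tert-butyldiphenylsilyloxy)phenyl]) | CC(C)(C)[Si](c1ccccc1)(c1ccccc1)Oc1cc(OCc5ccccc5)c(c(OCc5ccccc5)c1)[C@H]3c4c(OCc5ccccc5)cc(OCc5ccccc5)cc4O[C@H](c4cc(OCc5ccccc5)c(OCc5ccccc5)c(OCc5ccccc5)c4)[C@@H]3OCc5ccccc5 | intermediate
9 | octa-O-benzyl para-phenol (4β-[2,6-bis(benzyloxy)-4-hydroxyphenyl]) | Oc1cc(OCc5ccccc5)c(c(OCc5ccccc5)c1)[C@H]3c4c(OCc5ccccc5)cc(OCc5ccccc5)cc4O[C@H](c4cc(OCc5ccccc5)c(OCc5ccccc5)c(OCc5ccccc5)c4)[C@@H]3OCc5ccccc5 | intermediate
10 | salicylaldehyde (4β-[2,6-bis(benzyloxy)-3-formyl-4-hydroxyphenyl]) | O=Cc1c(O)cc(OCc5ccccc5)c([C@H]3c4c(OCc5ccccc5)cc(OCc5ccccc5)cc4O[C@H](c4cc(OCc5ccccc5)c(OCc5ccccc5)c(OCc5ccccc5)c4)[C@@H]3OCc5ccccc5)c1OCc5ccccc5 | intermediate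
11 | salicyl alcohol (4β-[2,6-bis(benzyloxy)-4-hydroxy-3-(hydroxymethyl)phenyl]) | OCc1c(O)cc(OCc5ccccc5)c([C@H]3c4c(OCc5ccccc5)cc(OCc5ccccc5)cc4O[C@H](c4cc(OCc5ccccc5)c(OCc5ccccc5)c(OCc5ccccc5)c4)[C@@H]3OCc5ccccc5)c1OCc5ccccc5 | intermediate
12 | 3,4,5-tris(benzyloxy)benzaldehyde | O=Cc1cc(OCc2ccccc2)c(OCc2ccccc2)c(OCc2ccccc2)c1 | starting material
13 | 1,2,3-tris(benzyloxy)-5-ethynylbenzene | C#Cc1cc(OCc2ccccc2)c(OCc2ccccc2)c(OCc2ccccc2)c1 | intermediate
14 | 3,4,5-tris(benzyloxy)benzoic acid | OC(=O)c1cc(OCc2ccccc2)c(OCc2ccccc2)c(OCc2ccccc2)c1 | starting material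
15 | (Z)-2-[3,4,5-tris(benzyloxy)phenyl]ethenyl 3,4,5-tris(benzyloxy)benzoate | O=C(O/C=C\c1cc(OCc5ccccc5)c(OCc5ccccc5)c(OCc5ccccc5)c1)c1cc(OCc5ccccc5)c(OCc5ccccc5)c(OCc5ccccc5)c1 | intermediate
16 | ortho-quinone methide of ring D (6-methylenecyclohexa-2,4-dienone carrying the upper unit) | C=C1C(=O)C=C(OCc5ccccc5)C([C@H]3c4c(OCc5ccccc5)cc(OCc5ccccc5)cc4O[C@H](c4cc(OCc5ccccc5)c(OCc5ccccc5)c(OCc5ccccc5)c4)[C@@H]3OCc5ccccc5)=C1OCc5ccccc5 | intermediate
17 | tetradeca-O-benzyl epigallocatechin-(4β→6)-epigallocatechin 3-O-gallate | O=C(O[C@@H]1Cc2c(cc(OCc5ccccc5)c([C@H]3c4c(OCc5ccccc5)cc(OCc5ccccc5)cc4O[C@H](c4cc(OCc5ccccc5)c(OCc5ccccc5)c(OCc5ccccc5)c4)[C@@H]3OCc5ccccc5)c2OCc5ccccc5)O[C@@H]1c1cc(OCc5ccccc5)c(OCc5ccccc5)c(OCc5ccccc5)c1)c1cc(OCc5ccccc5)c(OCc5ccccc5)c(OCc5ccccc5)c1 | intermediate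
18 | epigallocatechin-(4β→6)-epigallocatechin 3-O-gallate (CNP0204196.2) | O=C(O[C@@H]1Cc2c(cc(O)c([C@H]3c4c(O)cc(O)cc4O[C@H](c4cc(O)c(O)c(O)c4)[C@@H]3O)c2O)O[C@@H]1c1cc(O)c(O)c(O)c1)c1cc(O)c(O)c(O)c1 | target

**Step count**

Total: 13 steps. Longest linear sequence: 11 steps (steps 1–9, 12, 13); the enol gallate branch is 2 steps (10, 11).

**Steps most likely to fail**

1. Step 12. The addition may take the opposite regiochemical sense (aryl ending at C-3(L), acyloxy at C-2(L)), the cis geometry may be lost by rotation in a benzylic cation, the catalyst may discriminate the alkene faces poorly, and the methide may be consumed by Friedel–Crafts self-condensation with the electron-rich rings. The fallback abandons the cycloaddition for the classical flavan-4-yl cation condensation with a C-8-blocked nucleophile. It sets out from 2 (using 14 and 4) and returns at 18. The 3-OH of 2 is esterified with acid 14 (DCC, DMAP, CH2Cl2) to give octa-O-benzyl epigallocatechin gallate F1. NBS (CH2Cl2, −78 °C) brominates C-8 of ring A selectively and should give 8-bromo octa-O-benzyl epigallocatechin gallate F2. Condensation of F2 with electrophile 4 (TMSOTf cat., CH2Cl2, −78 °C) can then occur only at C-6 and from the β face, giving the 8(L)-bromo tetradeca-O-benzyl 4β→6 dimer F3. Hydrogenolysis over Pd(OH)2/C in the presence of Et3N removes the bromine together with the benzyl groups and gives 18.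

2. Step 5. Silylation may not discriminate the para phenol cleanly from the two ortho phenols, or may go on to bis-silylation. The fallback moves the differentiation from the adduct into the nucleophile; it sets out from 4 and returns at 8. Commercial 3,5-bis(benzyloxy)phenol is silylated (TBDPSCl, imidazole, DMF) to tert-butyl[3,5-bis(benzyloxy)phenoxy]diphenylsilane F4. Friedel–Crafts reaction of F4 with 4 (TMSOTf cat., CH2Cl2, −78 °C) is steered by the bulky silyl ether toward the carbon between the two benzyloxy groups and should give 8 after chromatographic removal of the regioisomer.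

3. Step 8. The very electron-rich phenol may over-react through its hydroxymethyl stage to methylene-bridged dimers, or formylation may stall. The fallback replaces formylation and reduction by a boron-templated ortho-hydroxymethylation; it sets out from 9 and returns at 11. Phenol 9 is heated with PhB(OH)2 and paraformaldehyde (propionic acid cat., toluene, reflux with water removal) to give the 2-phenyl-4H-1,3,2-benzodioxaborin fused to ring D F5, a storable masked salicyl alcohol. Transesterification with propane-1,3-diol (THF, rt) just before the key step releases 11.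

**Further compounds**

F1 | step 12 | octa-O-benzyl (−)-epigallocatechin 3-O-gallate | O=C(O[C@@H]1Cc2c(OCc5ccccc5)cc(OCc5ccccc5)cc2O[C@@H]1c1cc(OCc5ccccc5)c(OCc5ccccc5)c(OCc5ccccc5)c1)c1cc(OCc5ccccc5)c(OCc5ccccc5)c(OCc5ccccc5)c1
F2 | step 12 | 8-bromo octa-O-benzyl (−)-epigallocatechin 3-O-gallate | O=C(O[C@@H]1Cc2c(OCc5ccccc5)cc(OCc5ccccc5)c(Br)c2O[C@@H]1c1cc(OCc5ccccc5)c(OCc5ccccc5)c(OCc5ccccc5)c1)c1cc(OCc5ccccc5)c(OCc5ccccc5)c(OCc5ccccc5)c1
F3 | step 12 | 8(L)-bromo tetradeca-O-benzyl epigallocatechin-(4β→6)-epigallocatechin 3-O-gallate | O=C(O[C@@H]1Cc2c(c(Br)c(OCc5ccccc5)c([C@H]3c4c(OCc5ccccc5)cc(OCc5ccccc5)cc4O[C@H](c4cc(OCc5ccccc5)c(OCc5ccccc5)c(OCc5ccccc5)c4)[C@@H]3OCc5ccccc5)c2OCc5ccccc5)O[C@@H]1c1cc(OCc5ccccc5)c(OCc5ccccc5)c(OCc5ccccc5)c1)c1cc(OCc5ccccc5)c(OCc5ccccc5)c(OCc5ccccc5)c1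
F4 | step 5 | tert-butyl[3,5-bis(benzyloxy)phenoxy]diphenylsilane | CC(C)(C)[Si](c1ccccc1)(c1ccccc1)Oc1cc(OCc2ccccc2)cc(OCc2ccccc2)c1
F5 | step 8 | 2-phenyl-4H-1,3,2-benzodioxaborin of ring D (boronate of salicyl alcohol 11) | c1ccccc1B2OCc6c(O2)cc(OCc5ccccc5)c([C@H]3c4c(OCc5ccccc5)cc(OCc5ccccc5)cc4O[C@H](c4cc(OCc5ccccc5)c(OCc5ccccc5)c(OCc5ccccc5)c4)[C@@H]3OCc5ccccc5)c6OCc5ccccc5
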